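**Plan**

- Retrosynthesis first cuts the twelve O–CH3 bonds (every hydroxyl travels as a methyl ether), then the aryl C–O bond between the ring C oxygen and D1, giving an A–B–C phenol and a D–E aryl triflate.
- The A–B–C half is cut at the aryl C–O bonds to B1 and to ring C; each ring comes from a bromobenzaldehyde whose formyl group is the masked next phenol.
- Ring D is cut between D3 and D4. D4 bears the ether oxygen to ring E and lies between the oxygenated carbons D3 and D5, with the third oxygen on D1. This 1,3,5-oxygen pattern is that of a folded 3,5-dioxygenated hexanoate whose C6 is D4 and whose ester carbon is D3.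
- Forward, ring E (bought) is extended to the six-carbon chain, which is stored as a 4-benzyloxy-2-pyranone and folded into ring D. Rings A, B and C are joined by two coupling/oxidation cycles, the halves are joined at D1, and all methyl ethers are cleaved last.
- The target has no stereocentre; the only geometric element on the way, the (E) enol ether of the open chain, is fixed by the pyranone ring it comes from.

Key step: step 5

Assumption: 2,4,6-trimethoxyphenol, both bromodimethoxybenzaldehydes and sodium benzyl oxide (1.0 M in benzyl alcohol) are taken to be catalogue chemicals.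

**Route**

Step 1
Reactants: 1 3,4,5-trimethoxyphenol; 2 methyl bromoacetate
Product: 3 methyl 2-(3,4,5-trimethoxyphenoxy)acetate
Conditions: K2CO3, acetone, reflux
Reagents that add atoms: none
Why: Williamson ether synthesis, in which the phenoxide displaces bromide from the activated alpha-bromo ester by SN2.

Step 2
Reactants: 4 methyl acetoacetate; 3 methyl 2-(3,4,5-trimethoxyphenoxy)acetate
Product: 5 methyl 3,5-dioxo-6-(3,4,5-trimethoxyphenoxy)hexanoate
Conditions: 4 (2.2 equiv), NaH, THF, 0 °C; n-BuLi, 0 °C; then 3, 0 °C to rt; aq. HCl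
Reagents that add atoms: none
Why: Claisen-type acylation of the acetoacetate dianion at its terminal carbon by the ester should give the 3,5-dioxo ester, with excess dianion used because 5 is more acidic than 4 and is deprotonated as it forms.

Step 3
Reactants: 5 methyl 3,5-dioxo-6-(3,4,5-trimethoxyphenoxy)hexanoate
Product: 6 4-hydroxy-6-[(3,4,5-trimethoxyphenoxy)methyl]-2H-pyran-2-one
Conditions: DBU, toluene, 110 °C; then 1 M HCl
Reagents that add atoms: none
Why: Base-mediated lactonization of a 3,5-dioxo ester (enol oxygen of C5 onto the ester) is the standard entry to 6-substituted 4-hydroxy-2-pyranones.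

Step 4
Reactants: 6 4-hydroxy-6-[(3,4,5-trimethoxyphenoxy)methyl]-2H-pyran-2-one
Product: 7 4-(benzyloxy)-6-[(3,4,5-trimethoxyphenoxy)methyl]-2H-pyran-2-one
Conditions: BnOH, PPh3, DIAD, THF, 0 °C to rt
Reagents that add atoms: benzyl alcohol, OCc1ccccc1
Why: Mitsunobu O-alkylation of the acidic vinylogous-acid hydroxyl should etherify O4 and avoid the C3 benzylation that benzyl bromide and base can cause.

Step 5
Reactants: 7 4-(benzyloxy)-6-[(3,4,5-trimethoxyphenoxy)methyl]-2H-pyran-2-one
Product: 9 5-(benzyloxy)-2-(3,4,5-trimethoxyphenoxy)benzene-1,3-diol, via ring-opened benzyl keto ester 8 (not isolated)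
Conditions: BnONa (1.0 M in BnOH, 4 equiv), 1,4-dioxane, 100 °C, Ar; then 1 M HCl
Reagents that add atoms: sodium benzyl oxide, [Na+].[O-]Cc1ccccc1 (its benzyloxy group is built into 8 and leaves again in the ring closure; 9 is an isomer of 7)
Why: Proposed new method: benzyl oxide adds to the lactone carbonyl of 7 and opens it to the enolate of 8, in which the double bond inherited from the ring holds the ester carbon C1 and C4 on the same side; proton exchange in benzyl alcohol then gives the C6 enolate, favoured by the aryloxy group on C6, and this carbon attacks C1 with loss of benzyl oxide (Claisen condensation of the Dieckmann type), forming the D4–D3 bond. The closest known reaction is the alkoxide-induced conversion of 4-methoxy-6-methyl-2-pyranone into 5-methoxyresorcinol, which follows the same sequence with an unsubstituted methyl carbon as the nucleophile. Ring D closes in the 6-exo-trig mode, and the cyclohexenedione first formed enolizes to the resorcinol, whose deprotonation makes the closure irreversible. No stereocentre is created. The selectivity needed is C-acylation by C6: attack by the enolate oxygen only regenerates 7, which benzyl oxide reopens; deprotonation at C4 is reversible in the protic medium and that carbanion cannot reach C1; and the enol ether keeps C2 from being deprotonated, the event that in a free 3,5-dioxo ester such as 5 would turn the ester into an unreactive enolate under any base strong enough to enolize C6. Matching the alkoxide to the enol ether makes alkoxy exchange at C3 degenerate, and 9 emerges with O-D1 benzylated and O-D3/O-D5 free, so the three ring oxygens are already told apart.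

Step 6
Reactants: 9 5-(benzyloxy)-2-(3,4,5-trimethoxyphenoxy)benzene-1,3-diol
Product: 10 5-(benzyloxy)-1,3-dimethoxy-2-(3,4,5-trimethoxyphenoxy)benzene
Conditions: MeI, K2CO3, acetone, reflux
Reagents that add atoms: iodomethane, CI
Why: Williamson O-methylation of the two equivalent phenols, to which the benzyl ether and the diaryl ether are inert.

Step 7
Reactants: 10 5-(benzyloxy)-1,3-dimethoxy-2-(3,4,5-trimethoxyphenoxy)benzene
Product: 11 3,5-dimethoxy-4-(3,4,5-trimethoxyphenoxy)phenol
Conditions: H2 (1 atm), 10% Pd/C, EtOAc/MeOH, rt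
Reagents that add atoms: none
Why: Catalytic hydrogenolysis cleaves only the benzylic C–O bond, so O-D1 alone is unmasked while the methyl and diaryl ethers stay.

Step 8
Reactants: 11 3,5-dimethoxy-4-(3,4,5-trimethoxyphenoxy)phenol
Product: 12 3,5-dimethoxy-4-(3,4,5-trimethoxyphenoxy)phenyl trifluoromethanesulfonate
Conditions: Tf2O, pyridine, CH2Cl2, 0 °C
Reagents that add atoms: trifluoromethanesulfonic anhydride, O=S(=O)(OS(=O)(=O)C(F)(F)F)C(F)(F)F
Why: O-sulfonylation of an unhindered phenol (both ortho positions carry hydrogen) turns D1 into the electrophilic carbon for the fragment coupling.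

Step 9
Reactants: 13 2,4,6-trimethoxyphenol; 14 4-bromo-2,6-dimethoxybenzaldehyde
Product: 15 2,6-dimethoxy-4-(2,4,6-trimethoxyphenoxy)benzaldehyde
Conditions: CuI (10 mol %), picolinic acid (20 mol %), K3PO4, DMSO, 90 °C, Ar
Reagents that add atoms: none
Why: Ullmann-type C–O coupling with the monovalent copper/picolinic acid system, which accepts 2,6-disubstituted phenols, on a bromide that has no ortho substituent and is activated by the para formyl group.

Step 10
Reactants: 15 2,6-dimethoxy-4-(2,4,6-trimethoxyphenoxy)benzaldehyde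
Product: 17 2,6-dimethoxy-4-(2,4,6-trimethoxyphenoxy)phenol, via aryl formate 16 (not isolated)
Conditions: mCPBA, CH2Cl2, 0 °C to rt; NaHCO3 wash; then K2CO3 (cat.), MeOH, rt
Reagents that add atoms: mCPBA, O=C(OO)c1cccc(Cl)c1
Why: Baeyer–Villiger (Dakin-type) oxidation, in which the electron-rich 2,6-dimethoxyaryl group migrates to oxygen to give formate 16 and methanolysis frees the phenol flanked by two methoxy groups.

Step 11
Reactants: 17 2,6-dimethoxy-4-(2,4,6-trimethoxyphenoxy)phenol; 18 2-bromo-4,6-dimethoxybenzaldehyde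
Product: 19 2-[2,6-dimethoxy-4-(2,4,6-trimethoxyphenoxy)phenoxy]-4,6-dimethoxybenzaldehyde
Conditions: CuI (10 mol %), picolinic acid (20 mol %), K3PO4, DMSO, 100 °C, Ar
Reagents that add atoms: none
Why: The same Ullmann-type C–O coupling, here helped by the ortho formyl group, which activates the C–Br bond toward copper.

Step 12
Reactants: 19 2-[2,6-dimethoxy-4-(2,4,6-trimethoxyphenoxy)phenoxy]-4,6-dimethoxybenzaldehyde
Product: 21 2-[2,6-dimethoxy-4-(2,4,6-trimethoxyphenoxy)phenoxy]-4,6-dimethoxyphenol, via aryl formate 20 (not isolated)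
Conditions: mCPBA, CH2Cl2, 0 °C to rt; NaHCO3 wash; then K2CO3 (cat.), MeOH, rt
Reagents that add atoms: mCPBA, O=C(OO)c1cccc(Cl)c1
Why: Baeyer–Villiger (Dakin-type) oxidation of a 2,4,6-trioxygenated benzaldehyde, whose aryl group migrates readily, followed by methanolysis of formate 20 to the ring C phenol.

Step 13
Reactants: 21 2-[2,6-dimethoxy-4-(2,4,6-trimethoxyphenoxy)phenoxy]-4,6-dimethoxyphenol; 12 3,5-dimethoxy-4-(3,4,5-trimethoxyphenoxy)phenyl trifluoromethanesulfonate
Product: 22 1-[2,6-dimethoxy-4-(2,4,6-trimethoxyphenoxy)phenoxy]-2-[3,5-dimethoxy-4-(3,4,5-trimethoxyphenoxy)phenoxy]-3,5-dimethoxybenzene (the dodecamethyl ether of the target)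
Conditions: Pd(OAc)2 (5 mol %), tBuXPhos (10 mol %), K3PO4, toluene, 100 °C, Ar
Reagents that add atoms: none
Why: Buchwald–Hartwig-type C–O coupling by oxidative addition of the triflate to zerovalent palladium, exchange for the phenoxide of 21 and C–O reductive elimination, which the bulky di-tert-butylbiarylphosphine promotes even for a phenoxide with two ortho substituents.

Step 14
Reactants: 22 the dodecamethyl ether
Product: 23 5-[2,6-dihydroxy-4-(2,4,6-trihydroxyphenoxy)phenoxy]-4-[3,5-dihydroxy-4-(3,4,5-trihydroxyphenoxy)phenoxy]benzene-1,3-diol (CNP0227069.0)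
Conditions: BBr3 (24 equiv), CH2Cl2, −78 °C to rt; then degassed H2O, 0 °C
Reagents that add atoms: none
Why: Lewis-acid ether cleavage in which BBr3 binds each methoxy oxygen and bromide attacks the methyl carbon by SN2, so only O–CH3 bonds break and the four diaryl ether bonds, which offer no sp3 carbon, should survive.

**Compound list**

1 | 3,4,5-trimethoxyphenol | COc1cc(O)cc(OC)c1OC | starting material
2 | methyl bromoacetate | COC(=O)CBr | starting material
3 | methyl 2-(3,4,5-trimethoxyphenoxy)acetate | COC(=O)COc1cc(OC)c(OC)c(OC)c1 | intermediate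
4 | methyl acetoacetate | COC(=O)CC(C)=O | starting material
5 | methyl 3,5-dioxo-6-(3,4,5-trimethoxyphenoxy)hexanoate | COC(=O)CC(=O)CC(=O)COc1cc(OC)c(OC)c(OC)c1 | intermediate
6 | 4-hydroxy-6-[(3,4,5-trimethoxyphenoxy)methyl]-2H-pyran-2-one | O=c1cc(O)cc(COc2cc(OC)c(OC)c(OC)c2)o1 | intermediate
7 | 4-(benzyloxy)-6-[(3,4,5-trimethoxyphenoxy)methyl]-2H-pyran-2-one | O=c1cc(OCc2ccccc2)cc(COc2cc(OC)c(OC)c(OC)c2)o1 | intermediate
8 | benzyl (2E)-3-(benzyloxy)-5-oxo-6-(3,4,5-trimethoxyphenoxy)hex-2-enoate (formed as its sodium enolate) | O=C(OCc1ccccc1)/C=C(/OCc1ccccc1)CC(=O)COc1cc(OC)c(OC)c(OC)c1 | intermediate (not isolated)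
9 | 5-(benzyloxy)-2-(3,4,5-trimethoxyphenoxy)benzene-1,3-diol | Oc1cc(OCc2ccccc2)cc(O)c1Oc1cc(OC)c(OC)c(OC)c1 | intermediate
10 | 5-(benzyloxy)-1,3-dimethoxy-2-(3,4,5-trimethoxyphenoxy)benzene | COc1cc(OCc2ccccc2)cc(OC)c1Oc1cc(OC)c(OC)c(OC)c1 | intermediate
11 | 3,5-dimethoxy-4-(3,4,5-trimethoxyphenoxy)phenol | COc1cc(O)cc(OC)c1Oc1cc(OC)c(OC)c(OC)c1 | intermediate
12 | 3,5-dimethoxy-4-(3,4,5-trimethoxyphenoxy)phenyl trifluoromethanesulfonate | COc1cc(OS(=O)(=O)C(F)(F)F)cc(OC)c1Oc1cc(OC)c(OC)c(OC)c1 | intermediate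
13 | 2,4,6-trimethoxyphenol | COc1cc(OC)c(O)c(OC)c1 | starting material
14 | 4-bromo-2,6-dimethoxybenzaldehyde | COc1cc(Br)cc(OC)c1C=O | starting material
15 | 2,6-dimethoxy-4-(2,4,6-trimethoxyphenoxy)benzaldehyde | COc1cc(Oc2c(OC)cc(OC)cc2OC)cc(OC)c1C=O | intermediate
16 | 2,6-dimethoxy-4-(2,4,6-trimethoxyphenoxy)phenyl formate | COc1cc(Oc2c(OC)cc(OC)cc2OC)cc(OC)c1OC=O | intermediate (not isolated)
17 | 2,6-dimethoxy-4-(2,4,6-trimethoxyphenoxy)phenol | COc1cc(Oc2c(OC)cc(OC)cc2OC)cc(OC)c1O | intermediate
18 | 2-bromo-4,6-dimethoxybenzaldehyde | COc1cc(Br)c(C=O)c(OC)c1 | starting material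
19 | 2-[2,6-dimethoxy-4-(2,4,6-trimethoxyphenoxy)phenoxy]-4,6-dimethoxybenzaldehyde | COc1cc(OC)c(C=O)c(Oc2c(OC)cc(Oc3c(OC)cc(OC)cc3OC)cc2OC)c1 | intermediate
20 | 2-[2,6-dimethoxy-4-(2,4,6-trimethoxyphenoxy)phenoxy]-4,6-dimethoxyphenyl formate | COc1cc(OC)c(OC=O)c(Oc2c(OC)cc(Oc3c(OC)cc(OC)cc3OC)cc2OC)c1 | intermediate (not isolated)
21 | 2-[2,6-dimethoxy-4-(2,4,6-trimethoxyphenoxy)phenoxy]-4,6-dimethoxyphenol | COc1cc(OC)c(O)c(Oc2c(OC)cc(Oc3c(OC)cc(OC)cc3OC)cc2OC)c1 | intermediate
22 | 1-[2,6-dimethoxy-4-(2,4,6-trimethoxyphenoxy)phenoxy]-2-[3,5-dimethoxy-4-(3,4,5-trimethoxyphenoxy)phenoxy]-3,5-dimethoxybenzene | COc1cc(OC)c(Oc2cc(OC)c(Oc3cc(OC)c(OC)c(OC)c3)c(OC)c2)c(Oc2c(OC)cc(Oc3c(OC)cc(OC)cc3OC)cc2OC)c1 | intermediate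
23 | 5-[2,6-dihydroxy-4-(2,4,6-trihydroxyphenoxy)phenoxy]-4-[3,5-dihydroxy-4-(3,4,5-trihydroxyphenoxy)phenoxy]benzene-1,3-diol | Oc1cc(O)c(Oc2cc(O)c(Oc3cc(O)cc(O)c3Oc3cc(O)c(Oc4cc(O)c(O)c(O)c4)c(O)c3)c(O)c2)c(O)c1 | target

**Count and risks**

Total steps: 14. Longest linear sequence: 10 steps (steps 1–8, 13 and 14); the A–B–C branch (steps 9–12) is 4 steps.

Steps most likely to fail:

1. Step 5 (ring D closure). The chain may only shuttle between lactone 7 and open form 8 without the C6 enolate ever acylating C1, or the aryloxy ketone may degrade in hot alkoxide before the ring closes. The fallback uses only known chemistry and takes ring D from aldehyde 14 by a third coupling/oxidation cycle instead of building it from a chain. It sets out from phenol 21. Copper-catalysed coupling of 21 with 14 (CuI, picolinic acid, K3PO4, DMSO) should give 4-{2-[2,6-dimethoxy-4-(2,4,6-trimethoxyphenoxy)phenoxy]-4,6-dimethoxyphenoxy}-2,6-dimethoxybenzaldehyde F1. Baeyer–Villiger oxidation with mCPBA gives 4-{2-[2,6-dimethoxy-4-(2,4,6-trimethoxyphenoxy)phenoxy]-4,6-dimethoxyphenoxy}-2,6-dimethoxyphenyl formate F2 in the flask, and methanolysis (K2CO3, MeOH) frees 4-{2-[2,6-dimethoxy-4-(2,4,6-trimethoxyphenoxy)phenoxy]-4,6-dimethoxyphenoxy}-2,6-dimethoxyphenol F3, whose hydroxyl sits between two methoxy groups. A last copper-catalysed coupling of F3 with commercial 5-bromo-1,2,3-trimethoxybenzene comes back to the route at 22, so that steps 1–8 and 13 are no longer needed.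

2. Step 13 (fragment coupling). The phenoxide of 21 may attack sulfur of triflate 12 and take over the triflyl group, or the crowded phenoxide may fail to undergo reductive elimination from palladium, so that 11 and 21 are returned. The fallback replaces the palladium cycle by an aryne addition, which is known to tolerate hindered phenols, and sets out from phenol 11. Ortho-bromination with NBS (MeCN, −20 °C) should give 2-bromo-3,5-dimethoxy-4-(3,4,5-trimethoxyphenoxy)phenol F4. Silylation with hexamethyldisilazane gives [2-bromo-3,5-dimethoxy-4-(3,4,5-trimethoxyphenoxy)phenoxy]trimethylsilane F5 in the flask. Treatment with n-BuLi at −78 °C (bromine–lithium exchange and shift of silicon from oxygen to carbon, a retro-Brook rearrangement) and then Tf2O gives 3,5-dimethoxy-4-(3,4,5-trimethoxyphenoxy)-2-(trimethylsilyl)phenyl trifluoromethanesulfonate F6. With CsF in MeCN at rt, F6 releases the aryne across D1–D2; the phenoxide of 21 adds at D1, the aryne carbon remote from the D3 methoxy group, and protonation at D2 comes back to the route at 22.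

3. Step 14 (global demethylation). Cleavage of the flanked methyl ethers may stop short of completion, and the very electron-rich polyphenol may be oxidized by air during aqueous isolation. The fallback is a capture-and-release sequence that sets out from 22. The BBr3 cleavage is run as before, but the crude polyphenol is not isolated; it is acetylated at once (Ac2O, pyridine, DMAP) to the dodecaacetate of 23 F7. This ester is air-stable and can be chromatographed free of partly methylated material, which can be put through cleavage and acetylation again. Acid-catalysed methanolysis (HCl in degassed MeOH, rt), which never forms a phenoxide, then releases the phenols and comes back to the route at 23.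

**Further compounds**

F1 | step 5 | 4-{2-[2,6-dimethoxy-4-(2,4,6-trimethoxyphenoxy)phenoxy]-4,6-dimethoxyphenoxy}-2,6-dimethoxybenzaldehyde | O=Cc1c(OC)cc(Oc2c(OC)cc(OC)cc2Oc2c(OC)cc(Oc3c(OC)cc(OC)cc3OC)cc2OC)cc1OC
F2 | step 5 | 4-{2-[2,6-dimethoxy-4-(2,4,6-trimethoxyphenoxy)phenoxy]-4,6-dimethoxyphenoxy}-2,6-dimethoxyphenyl formate | O=COc1c(OC)cc(Oc2c(OC)cc(OC)cc2Oc2c(OC)cc(Oc3c(OC)cc(OC)cc3OC)cc2OC)cc1OC
F3 | step 5 | 4-{2-[2,6-dimethoxy-4-(2,4,6-trimethoxyphenoxy)phenoxy]-4,6-dimethoxyphenoxy}-2,6-dimethoxyphenol | Oc1c(OC)cc(Oc2c(OC)cc(OC)cc2Oc2c(OC)cc(Oc3c(OC)cc(OC)cc3OC)cc2OC)cc1OC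
F4 | step 13 | 2-bromo-3,5-dimethoxy-4-(3,4,5-trimethoxyphenoxy)phenol | COc1cc(O)c(Br)c(OC)c1Oc1cc(OC)c(OC)c(OC)c1
F5 | step 13 | [2-bromo-3,5-dimethoxy-4-(3,4,5-trimethoxyphenoxy)phenoxy]trimethylsilane | COc1cc(O[Si](C)(C)C)c(Br)c(OC)c1Oc1cc(OC)c(OC)c(OC)c1
F6 | step 13 | 3,5-dimethoxy-4-(3,4,5-trimethoxyphenoxy)-2-(trimethylsilyl)phenyl trifluoromethanesulfonate | COc1cc(OS(=O)(=O)C(F)(F)F)c([Si](C)(C)C)c(OC)c1Oc1cc(OC)c(OC)c(OC)c1
F7 | step 14 | dodecaacetate of 23 | CC(=O)Oc1cc(OC(C)=O)c(Oc2cc(OC(C)=O)c(Oc3cc(OC(C)=O)cc(OC(C)=O)c3Oc3cc(OC(C)=O)c(Oc4cc(OC(C)=O)c(OC(C)=O)c(OC(C)=O)c4)c(OC(C)=O)c3)c(OC(C)=O)c2)c(OC(C)=O)c1
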